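**Plan**
- Retrosynthesis: the three phenols are first masked as benzyl ethers; then C1–C2 and C2–C3 of the tetralone are cut, which removes C2. C2 is a lone CH2 between the carbonyl carbon C1 and C3, so the cyclohexanone ring is the five-membered ring of a 3-arylindan-1-one with one carbon inserted between C=O and the α-carbon.
- The indanone is cut at the C3–C3a aryl bond and at the enone C=C, giving a 2-bromoacetophenone (from bromohydroquinone) and a naphthaldehyde (from 5-methoxy-1-naphthol).
- Forward: aldehyde 5 (steps 1–3) and ketone 9 (steps 4–5) are joined to a chalcone; the five-membered ring closes by asymmetric reductive Heck cyclisation; the silyl enol ether is cyclopropanated; opening of the shared cyclopropane bond gives the six-membered ring; dechlorination and debenzylation finish.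
- Stereochemistry: the only stereocentre of the target, C4 (S), is set by the chiral bisphosphine on palladium in step 7 and is not touched again. The two cyclopropane centres and the C–Cl centre are transient.

Key step: step 9

Remarks on the chemistry: the (R)-bisphosphine in step 7 is assumed to give the 3S-indanone; if a test run shows the opposite sense, the (S)-ligand is used and nothing else changes. Compound 16 is drawn as the expected 3,4-trans epimer; its C3 epimer would converge in step 11.

**Route**

Step 1
Reactants: 1 5-methoxy-1-naphthol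
Product: 2 4-bromo-5-methoxynaphthalen-1-ol
Conditions: NBS (1.0 equiv), MeCN, −20 to 0 °C, dark
Reagents that add atoms: N-bromosuccinimide O=C1CCC(=O)N1Br
Why: Electrophilic aromatic bromination, in which the free naphthol OH activates its para position C4 far more than the methoxy group activates the other ring, and NBS in acetonitrile favours para over ortho attack on 1-naphthols.

Step 2
Reactants: 2 4-bromo-5-methoxynaphthalen-1-ol
Product: 3 1-(benzyloxy)-4-bromo-5-methoxynaphthalene
Conditions: BnBr, K2CO3, DMF, rt
Reagents that add atoms: benzyl bromide BrCc1ccccc1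
Why: Williamson ether synthesis, the naphthoxide being alkylated on oxygen by the reactive benzylic bromide.

Step 3
Reactants: 3 1-(benzyloxy)-4-bromo-5-methoxynaphthalene
Product: 5 4-(benzyloxy)-8-methoxynaphthalene-1-carbaldehyde, via naphthyllithium 4 (not isolated)
Conditions: n-BuLi, THF, −78 °C; DMF, −78 °C to rt; 1 M HCl
Reagents that add atoms: n-butyllithium [Li]CCCC (lithium of 4 only); N,N-dimethylformamide CN(C)C=O (the CHO group)
Why: Bromine–lithium exchange outruns any deprotonation at −78 °C, the peri-methoxy group stabilises the naphthyllithium, and DMF formylates it (Bouveault aldehyde synthesis).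

Step 4
Reactants: 6 2-bromobenzene-1,4-diol (bromohydroquinone)
Product: 7 1,4-bis(benzyloxy)-2-bromobenzene
Conditions: BnBr (2.2 equiv), K2CO3, DMF, rt to 50 °C
Reagents that add atoms: benzyl bromide BrCc1ccccc1
Why: Twofold Williamson ether synthesis on both phenoxide oxygens.

Step 5
Reactants: 7 1,4-bis(benzyloxy)-2-bromobenzene
Product: 9 1-[3,6-bis(benzyloxy)-2-bromophenyl]ethan-1-one, via aryllithium 8 (not isolated)
Conditions: LiN(iPr)2, THF, −78 °C; MeC(O)N(OMe)Me, −78 to −40 °C; 1 M HCl
Reagents that add atoms: lithium diisopropylamide [Li]N(C(C)C)C(C)C (lithium of 8 only); N-methoxy-N-methylacetamide CC(=O)N(C)OC (the acetyl group)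
Why: Directed ortho-lithiation removes the most acidic ring proton, the one flanked by bromine and a benzyloxy group, and the aryllithium, kept cold so that LiBr is not lost to an aryne, is acylated through the stable chelated adduct of the Weinreb ketone synthesis.

Step 6
Reactants: 9 1-[3,6-bis(benzyloxy)-2-bromophenyl]ethan-1-one; 5 4-(benzyloxy)-8-methoxynaphthalene-1-carbaldehyde
Product: 11 (2E)-1-[3,6-bis(benzyloxy)-2-bromophenyl]-3-[4-(benzyloxy)-8-methoxynaphthalen-1-yl]prop-2-en-1-one, via aldol adduct 10 (not isolated)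
Conditions: KOH, EtOH/THF, rt
Reagents that add atoms: none
Why: Claisen–Schmidt condensation, in which only the ketone can enolise, the aldehyde cannot, and E1cB dehydration of the aldol gives the conjugated E-enone.

Step 7
Reactants: 11 (2E)-1-[3,6-bis(benzyloxy)-2-bromophenyl]-3-[4-(benzyloxy)-8-methoxynaphthalen-1-yl]prop-2-en-1-one
Product: 12 (3S)-4,7-bis(benzyloxy)-3-[4-(benzyloxy)-8-methoxynaphthalen-1-yl]-2,3-dihydro-1H-inden-1-one
Conditions: Pd(OAc)2 (5 mol %), (R)-3,5-Xyl-MeO-BIPHEP (6 mol %), HCO2H, iPr2NEt, ethylene glycol/DMF, 80 °C; aq. NaHCO3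
Reagents that add atoms: none
Why: Intramolecular asymmetric reductive Heck reaction, in which zerovalent palladium inserts into the C–Br bond, the aryl group adds to the enone β-carbon in the enantio-determining migratory insertion that closes the five-membered ring, and the palladium enolate is released by protonation while formate returns divalent palladium to the zerovalent state; the chiral bisphosphine sets C3 as S by reagent control.

Step 8
Reactants: 12 (3S)-4,7-bis(benzyloxy)-3-[4-(benzyloxy)-8-methoxynaphthalen-1-yl]-2,3-dihydro-1H-inden-1-one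
Product: 13 (1S)-4,7-bis(benzyloxy)-1-[4-(benzyloxy)-8-methoxynaphthalen-1-yl]-3-[(trimethylsilyl)oxy]-1H-indene
Conditions: Me3SiOTf, iPr2NEt, CH2Cl2, −78 to −20 °C; cold aq. NaHCO3; used without storage
Reagents that add atoms: trimethylsilyl trifluoromethanesulfonate C[Si](C)(C)OS(=O)(=O)C(F)(F)F
Why: Soft enolisation, in which the silyl triflate activates the carbonyl and the hindered amine removes a C2 proton (the only α-protons present), while low temperature and a weak, bulky base leave the indenylic C1–H of the stereocentre alone.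

Step 9
Reactants: 13 (1S)-4,7-bis(benzyloxy)-1-[4-(benzyloxy)-8-methoxynaphthalen-1-yl]-3-[(trimethylsilyl)oxy]-1H-indene; 14 diiodomethane
Product: 15 (1aS,6S,6aR)-2,5-bis(benzyloxy)-6-[4-(benzyloxy)-8-methoxynaphthalen-1-yl]-1a-[(trimethylsilyl)oxy]-1,1a,6,6a-tetrahydrocyclopropa[a]indene (CH2 bridge anti to the naphthyl group)
Conditions: Et2Zn (3 equiv), CH2I2 (3 equiv), CH2Cl2, 0 °C to rt; pyridine, aq. NaHCO3
Reagents that add atoms: diiodomethane ICI (the CH2 group, C1 of 15)
Why: Et2Zn and CH2I2 exchange to the zinc carbenoid EtZnCH2I, which hands its methylene to the electron-rich enol ether C=C through a concerted butterfly transition state, so that the later tetralone bonds C1–C2 and C2–C3 (here C1a–C1 and C1–C6a) form in one event. The closest known reaction type is the Furukawa variant of the Simmons–Smith cyclopropanation of cyclic silyl enol ethers. The three-membered ring closes by this single [2+1] addition, stereospecifically cis across the former double bond, which fixes the ring fusion. C1a and C6a are set together by substrate control, because the naphthyl group at C6 shields one face of the nearly planar indene and the carbenoid adds to the other. The step needs chemoselectivity for the enol ether over the arenes and retention of the C6–H configuration; the enol ether is the only non-aromatic, nucleophilic C=C, and the neutral, non-basic medium cannot ionise the indenylic C–H. Facial selectivity is not critical, since both new centres are erased in steps 10 and 11.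

Step 10
Reactants: 15 (1aS,6S,6aR)-2,5-bis(benzyloxy)-6-[4-(benzyloxy)-8-methoxynaphthalen-1-yl]-1a-[(trimethylsilyl)oxy]-1,1a,6,6a-tetrahydrocyclopropa[a]indene
Product: 16 (3S,4S)-5,8-bis(benzyloxy)-4-[4-(benzyloxy)-8-methoxynaphthalen-1-yl]-3-chloro-3,4-dihydronaphthalen-1(2H)-one
Conditions: FeCl3 (2.2 equiv), DMF, 0 °C; cold 1 M HCl; used crude
Reagents that add atoms: iron trichloride Cl[Fe](Cl)Cl (the chlorine at C3)
Why: Oxidative ring opening of a siloxycyclopropane, in which trivalent iron takes the oxygen from silicon, one-electron transfer gives an oxygen-centred radical that cleaves the internal C1a–C6a bond (secondary rather than primary radical, relief of bicyclic strain) to expand the five- to the six-membered ring, and a second FeCl3 transfers chlorine to the C3 radical anti to the naphthyl group.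

Step 11
Reactants: 16 (3S,4S)-5,8-bis(benzyloxy)-4-[4-(benzyloxy)-8-methoxynaphthalen-1-yl]-3-chloro-3,4-dihydronaphthalen-1(2H)-one
Product: 17 (4S)-5,8-bis(benzyloxy)-4-[4-(benzyloxy)-8-methoxynaphthalen-1-yl]-3,4-dihydronaphthalen-1(2H)-one
Conditions: Bu3SnH (1.5 equiv), (PhSe)2 (10 mol %), AIBN (cat.), PhH, 80 °C
Reagents that add atoms: none
Why: Radical chain dehalogenation under neutral conditions, which avoids loss of HCl and aromatisation to the naphthol, with benzeneselenol formed from (PhSe)2 delivering hydrogen to the C3 radical fast enough to forestall a 1,2-aryl shift or reclosure to the cyclopropyloxy radical.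

Step 12
Reactants: 17 (4S)-5,8-bis(benzyloxy)-4-[4-(benzyloxy)-8-methoxynaphthalen-1-yl]-3,4-dihydronaphthalen-1(2H)-one
Product: 18 (4S)-5,8-dihydroxy-4-(4-hydroxy-8-methoxynaphthalen-1-yl)-3,4-dihydronaphthalen-1(2H)-one (CNP0584478.1)
Conditions: BCl3, C6HMe5, CH2Cl2, −78 °C; MeOH; work-up under argon
Reagents that add atoms: none
Why: Lewis acid debenzylation, in which BCl3 activates each benzyl ether, pentamethylbenzene traps the benzyl cation by Friedel–Crafts alkylation, and at −78 °C the unchelated naphthyl methyl ether and the benzylic stereocentre are left intact.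

**Compound list**

1 | 5-methoxy-1-naphthol | COc1cccc2c(O)cccc12 | starting material
2 | 4-bromo-5-methoxynaphthalen-1-ol | COc1cccc2c(O)ccc(Br)c12 | intermediate
3 | 1-(benzyloxy)-4-bromo-5-methoxynaphthalene | COc1cccc2c(OCc3ccccc3)ccc(Br)c12 | intermediate
4 | [4-(benzyloxy)-8-methoxynaphthalen-1-yl]lithium | COc1cccc2c(OCc3ccccc3)ccc([Li])c12 | intermediate
5 | 4-(benzyloxy)-8-methoxynaphthalene-1-carbaldehyde | COc1cccc2c(OCc3ccccc3)ccc(C=O)c12 | intermediate
6 | 2-bromobenzene-1,4-diol (bromohydroquinone) | Oc1ccc(O)c(Br)c1 | starting material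
7 | 1,4-bis(benzyloxy)-2-bromobenzene | Brc1cc(OCc2ccccc2)ccc1OCc1ccccc1 | intermediate
8 | [3,6-bis(benzyloxy)-2-bromophenyl]lithium | [Li]c1c(Br)c(OCc2ccccc2)ccc1OCc1ccccc1 | intermediate
9 | 1-[3,6-bis(benzyloxy)-2-bromophenyl]ethan-1-one | CC(=O)c1c(Br)c(OCc2ccccc2)ccc1OCc1ccccc1 | intermediate
10 | 1-[3,6-bis(benzyloxy)-2-bromophenyl]-3-[4-(benzyloxy)-8-methoxynaphthalen-1-yl]-3-hydroxypropan-1-one (racemic aldol adduct) | COc1cccc2c(OCc3ccccc3)ccc(C(O)CC(=O)c4c(Br)c(OCc5ccccc5)ccc4OCc6ccccc6)c12 | intermediate
11 | (2E)-1-[3,6-bis(benzyloxy)-2-bromophenyl]-3-[4-(benzyloxy)-8-methoxynaphthalen-1-yl]prop-2-en-1-one | COc1cccc2c(OCc3ccccc3)ccc(/C=C/C(=O)c4c(Br)c(OCc5ccccc5)ccc4OCc6ccccc6)c12 | intermediate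
12 | (3S)-4,7-bis(benzyloxy)-3-[4-(benzyloxy)-8-methoxynaphthalen-1-yl]-2,3-dihydro-1H-inden-1-one | COc1cccc2c(OCc3ccccc3)ccc([C@@H]4CC(=O)c5c(OCc6ccccc6)ccc(OCc7ccccc7)c54)c12 | intermediate
13 | (1S)-4,7-bis(benzyloxy)-1-[4-(benzyloxy)-8-methoxynaphthalen-1-yl]-3-[(trimethylsilyl)oxy]-1H-indene | COc1cccc2c(OCc3ccccc3)ccc([C@@H]4C=C(O[Si](C)(C)C)c5c(OCc6ccccc6)ccc(OCc7ccccc7)c54)c12 | intermediate
14 | diiodomethane | ICI | starting material
15 | (1aS,6S,6aR)-2,5-bis(benzyloxy)-6-[4-(benzyloxy)-8-methoxynaphthalen-1-yl]-1a-[(trimethylsilyl)oxy]-1,1a,6,6a-tetrahydrocyclopropa[a]indene | COc1cccc2c(OCc3ccccc3)ccc([C@@H]4[C@H]5C[C@@]5(O[Si](C)(C)C)c6c(OCc7ccccc7)ccc(OCc8ccccc8)c64)c12 | intermediate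
16 | (3S,4S)-5,8-bis(benzyloxy)-4-[4-(benzyloxy)-8-methoxynaphthalen-1-yl]-3-chloro-3,4-dihydronaphthalen-1(2H)-one | COc1cccc2c(OCc3ccccc3)ccc([C@@H]4[C@@H](Cl)CC(=O)c5c(OCc6ccccc6)ccc(OCc7ccccc7)c54)c12 | intermediate
17 | (4S)-5,8-bis(benzyloxy)-4-[4-(benzyloxy)-8-methoxynaphthalen-1-yl]-3,4-dihydronaphthalen-1(2H)-one | COc1cccc2c(OCc3ccccc3)ccc([C@@H]4CCC(=O)c5c(OCc6ccccc6)ccc(OCc7ccccc7)c54)c12 | intermediate
18 | (4S)-5,8-dihydroxy-4-(4-hydroxy-8-methoxynaphthalen-1-yl)-3,4-dihydronaphthalen-1(2H)-one | COc1cccc2c(O)ccc([C@@H]3CCC(=O)c4c(O)ccc(O)c43)c12 | target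

**Step count**

Total: 12 steps. Longest linear sequence: 10 steps (1 → 2 → 3 → 5 → 11 → 12 → 13 → 15 → 16 → 17 → 18); the ketone branch 6 → 7 → 9 adds two steps.

**Steps most likely to fail**

Step 7. Oxidative addition into the doubly ortho-substituted, electron-rich C–Br bond and the 5-endo insertion of an enone carrying the bulky peri-methoxynaphthyl group may be slower than formate reduction of the aryl–palladium species (hydrodebromination), or the insertion may show poor facial discrimination. The fallback sets out from chalcone 11. Miyaura borylation (B2pin2, PdCl2(dppf), KOAc, dioxane, 80 °C) would give the pinacol boronate (2E)-1-[3,6-bis(benzyloxy)-2-(4,4,5,5-tetramethyl-1,3,2-dioxaborolan-2-yl)phenyl]-3-[4-(benzyloxy)-8-methoxynaphthalen-1-yl]prop-2-en-1-one F1. An intramolecular conjugate addition of the arylboron group to the enone under monovalent rhodium ([RhCl(C2H4)2]2, MonoPhos (one enantiomer, that giving the 3S-indanone) or a chiral diene, aq. KOH, toluene, 60 °C) would then close the five-membered ring and come back to indanone 12. No hydride source is present, so reduction cannot compete.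

Step 10. The external instead of the internal cyclopropane bond may cleave, HCl may be lost from the β-chloroketone with tautomerisation to the achiral naphthol, or trivalent iron may oxidise the electron-rich dialkoxyarenes. The fallback sets out from 15. Buffered desilylation (Bu4NF/AcOH, THF, 0 °C) would give the free cyclopropanol (1aS,6S,6aR)-2,5-bis(benzyloxy)-6-[4-(benzyloxy)-8-methoxynaphthalen-1-yl]-6,6a-dihydrocyclopropa[a]inden-1a(1H)-ol F2. This would be opened with manganese tris(pyridine-2-carboxylate), Mn(O2CC5H4N)3 (trivalent manganese), in DMF at 0 °C in the presence of Bu3SnH. The β-keto radical is then capped by hydrogen instead of chlorine, at a temperature where radical rearrangement is slow, and no leaving group is ever placed β to the ketone. The sequence comes back at tetralone 17, bypassing 16.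

Step 8. The product is a 1H-indene whose C1–H is indenylic and doubly benzylic, so amine-mediated deprotonation or a 1,3-proton shift could erode the enantiomeric purity before the cyclopropane is in place. The fallback sets out from indanone 12. Deprotonation with LiN(SiMe3)2 (0.98 equiv, THF, −78 °C) and treatment of the lithium enolate with the samarium carbenoid made from CH2I2 and SmI2 (divalent samarium, −78 °C to rt) would give the cyclopropanol (1aS,6S,6aR)-2,5-bis(benzyloxy)-6-[4-(benzyloxy)-8-methoxynaphthalen-1-yl]-6,6a-dihydrocyclopropa[a]inden-1a(1H)-ol F3 (the same compound as F2) directly. A neutral indene is never exposed to base. Silylation (Me3SiCl, imidazole, CH2Cl2, 0 °C) comes back to 15.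

**Further compounds**

F1 | step 7 | (2E)-1-[3,6-bis(benzyloxy)-2-(4,4,5,5-tetramethyl-1,3,2-dioxaborolan-2-yl)phenyl]-3-[4-(benzyloxy)-8-methoxynaphthalen-1-yl]prop-2-en-1-one | COc1cccc2c(OCc3ccccc3)ccc(/C=C/C(=O)c4c(B5OC(C)(C)C(C)(C)O5)c(OCc6ccccc6)ccc4OCc7ccccc7)c12
F2 | step 10 | (1aS,6S,6aR)-2,5-bis(benzyloxy)-6-[4-(benzyloxy)-8-methoxynaphthalen-1-yl]-6,6a-dihydrocyclopropa[a]inden-1a(1H)-ol | COc1cccc2c(OCc3ccccc3)ccc([C@@H]4[C@H]5C[C@@]5(O)c6c(OCc7ccccc7)ccc(OCc8ccccc8)c64)c12
F3 | step 8 | (1aS,6S,6aR)-2,5-bis(benzyloxy)-6-[4-(benzyloxy)-8-methoxynaphthalen-1-yl]-6,6a-dihydrocyclopropa[a]inden-1a(1H)-ol | COc1cccc2c(OCc3ccccc3)ccc([C@@H]4[C@H]5C[C@@]5(O)c6c(OCc7ccccc7)ccc(OCc8ccccc8)c64)c12
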